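**Strategy**

The oxane ring is not made by etherification but grown from a cyclopentanone. Its oxygen O1 lies between two fully substituted carbons, stereogenic C2 (methyl, side chain) and C6 (gem-dimethyl). A Baeyer–Villiger oxidation of an α-quaternary cyclopentanone inserts O1 between the carbonyl carbon and the quaternary carbon with retention: in one operation the five-membered carbocycle becomes the six-membered lactone, and an all-carbon quaternary centre, set by palladium-catalysed decarboxylative allylation, becomes the tertiary ether stereocentre. The precursor is an (S)-2-methyl-2-alkylcyclopentanone whose chain carries the C7 methyl centre from (R)-β-citronellene. The lactone carbonyl is then turned into C6(CH3)2, and an (S)-glycerate unit supplies the ene-diol terminus.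

Key step: step 6

Assumption: the sense of induction in step 2 is taken from the six-membered series, where the (S)-ligand gives the (S)-ketone; the (R)-ligand is therefore used to obtain (R)-4.

**Route**

Step 1
Reactants: 1 diallyl adipate
Product: 3 allyl 1-methyl-2-oxocyclopentane-1-carboxylate (racemic), via sodium enolate of allyl 2-oxocyclopentane-1-carboxylate 2 (not isolated)
Conditions: NaH (1.05 equiv), THF, 40 °C; then MeI (1.5 equiv), 40 °C
Reagents that add atoms: iodomethane, CI
Why: Dieckmann condensation closes the five-membered β-keto ester, whose sodium enolate is C-methylated in the same flask; the stereocentre formed is racemic and is erased in step 2.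

Step 2
Reactants: 3 allyl 1-methyl-2-oxocyclopentane-1-carboxylate
Product: 4 (2R)-2-methyl-2-(prop-2-en-1-yl)cyclopentan-1-one
Conditions: Pd2(dba)3 (2.5 mol %), (R)-t-BuPHOX (6.25 mol %), toluene, 25 °C
Reagents that add atoms: none
Why: Decarboxylative asymmetric allylic alkylation (Tsuji–Trost type): zerovalent palladium ionizes the allyl ester, CO2 is lost and the PHOX-bound allylpalladium enolate recombines at the methyl-bearing carbon, so both enantiomers of 3 should converge on (R)-4 with the enolate face chosen by the ligand.

Step 3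
Reactants: 5 (R)-3,7-dimethylocta-1,6-diene ((R)-β-citronellene)
Product: 7 (R)-4-methylhex-5-en-1-ol, via (R)-4-methylhex-5-enal 6 (not isolated)
Conditions: O3 (1.0 equiv), CH2Cl2/MeOH, −78 °C; then NaBH4, −78 → 0 °C
Reagents that add atoms: ozone, [O-][O+]=O
Why: Ozonolysis with reductive work-up: electrophilic ozone should cleave the electron-rich trisubstituted alkene well before the vinyl group, and borohydride reduces the aldehyde without touching the stereocentre.

Step 4
Reactants: 7 (R)-4-methylhex-5-en-1-ol
Product: 8 (R)-6-chloro-3-methylhex-1-ene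
Conditions: PPh3, N-chlorosuccinimide, CH2Cl2, 0 → 25 °C
Reagents that add atoms: N-chlorosuccinimide, ClN1C(=O)CCC1=O
Why: Appel-type chlorination through the alkoxyphosphonium salt, an SN2 displacement at a primary carbon remote from the stereocentre.

Step 5
Reactants: 4 (2R)-2-methyl-2-(prop-2-en-1-yl)cyclopentan-1-one; 8 (R)-6-chloro-3-methylhex-1-ene
Product: 10 (2S)-2-[(4S)-7-chloro-4-methylheptyl]-2-methylcyclopentan-1-one, via (2R)-2-[(4R)-7-chloro-4-methylhept-2-en-1-yl]-2-methylcyclopentan-1-one 9 (not isolated)
Conditions: 8 (3 equiv), second-generation Hoveyda–Grubbs catalyst [RuCl2(H2IMes)(=CH-C6H4-2-O-i-Pr)] (5 mol %), CH2Cl2, 40 °C; then solvent exchange to EtOAc, H2 (1 atm), Pd/C, 25 °C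
Reagents that add atoms: none
Why: Olefin cross-metathesis of the unhindered allyl group with the allylically branched, slowly homodimerizing partner used in excess should give 9, and heterogeneous hydrogenation then removes the alkene (and its E/Z question) while ketone, primary chloride and both stereocentres stay untouched (the descriptors change only through CIP priorities).

Step 6
Reactants: 10 (2S)-2-[(4S)-7-chloro-4-methylheptyl]-2-methylcyclopentan-1-one
Product: 11 (6S)-6-[(4S)-7-chloro-4-methylheptyl]-6-methyloxan-2-one
Conditions: mCPBA (1.5 equiv), NaHCO3, CH2Cl2, 0 → 25 °C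
Reagents that add atoms: 3-chloroperoxybenzoic acid, OOC(=O)c1cccc(Cl)c1
Why: Baeyer–Villiger oxidation: the peracid adds to the ketone to give the Criegee adduct, and the α-carbon best able to carry positive charge, the quaternary C2, migrates from carbon to the peroxide oxygen as 3-chlorobenzoate leaves. The closest known reaction type is the peracid ring expansion of α,α-disubstituted cycloalkanones to lactones. The six-membered ring is not closed by cyclization but arises by ring expansion, a 1,2-shift that inserts one oxygen atom into the C1–C2 bond of the five-membered ring. No new stereocentre forms; the migrating carbon keeps its configuration (retention), so the allylation-derived centre becomes the (S)-configured tertiary ether carbon. The step needs regioselectivity (quaternary over methylene migration), secured by the migratory aptitude tertiary alkyl > primary alkyl, and chemoselectivity, secured because the alkene was hydrogenated in step 5 and the primary chloride is inert to peracid.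

Step 7
Reactants: 11 (6S)-6-[(4S)-7-chloro-4-methylheptyl]-6-methyloxan-2-one
Product: 12 (6S)-6-[(4S)-7-chloro-4-methylheptyl]-2,6-dimethyloxan-2-ol (both C2 epimers; may equilibrate with its open hydroxy-ketone tautomer)
Conditions: MeLi (1.1 equiv), THF, −78 °C; AcOH quench at −78 °C
Reagents that add atoms: methyllithium, [Li]C
Why: 1,2-Addition of one equivalent of methyllithium to the δ-lactone should stop at the lithium hemiketalate, which is stable at −78 °C and is protonated cold (lactone-to-lactol addition); the new anomeric centre is of no consequence because it is flattened in step 8.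

Step 8
Reactants: 12 (6S)-6-[(4S)-7-chloro-4-methylheptyl]-2,6-dimethyloxan-2-ol
Product: 13 (2S)-2-[(4S)-7-chloro-4-methylheptyl]-2,6,6-trimethyloxane
Conditions: AlMe3 (4 equiv), TMSOTf (0.2 equiv), CH2Cl2, −78 → 0 °C
Reagents that add atoms: trimethylaluminium, C[Al](C)C
Why: Lewis-acid-promoted substitution of a cyclic hemiketal (C-glycosidation type): ionization gives the endocyclic tertiary oxocarbenium ion, which takes a methyl group from aluminium to give the gem-dimethyl carbon C6, so no stereocentre forms and C2 is not involved.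

Step 9
Reactants: 14 methyl (4S)-2,2-dimethyl-1,3-dioxolane-4-carboxylate
Product: 15 (4S)-N-methoxy-N,2,2-trimethyl-1,3-dioxolane-4-carboxamide
Conditions: MeNHOMe·HCl (1.5 equiv), i-PrMgCl (3 equiv), THF, −20 → 0 °C
Reagents that add atoms: N,O-dimethylhydroxylamine hydrochloride, CNOC.Cl
Why: Weinreb amide formation from the ester with the chloromagnesium amide generated in situ; the low temperature should keep the α-alkoxy stereocentre intact.

Step 10
Reactants: 13 (2S)-2-[(4S)-7-chloro-4-methylheptyl]-2,6,6-trimethyloxane; 15 (4S)-N-methoxy-N,2,2-trimethyl-1,3-dioxolane-4-carboxamide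
Product: 17 (5S)-1-[(4S)-2,2-dimethyl-1,3-dioxolan-4-yl]-5-methyl-8-[(2S)-2,6,6-trimethyloxan-2-yl]octan-1-one, via {(4S)-4-methyl-7-[(2S)-2,6,6-trimethyloxan-2-yl]heptyl}magnesium chloride 16 (not isolated)
Conditions: Mg turnings (activated by 1,2-dibromoethane), THF, 65 °C; then 15, THF, 0 °C; aq NH4Cl
Reagents that add atoms: none
Why: Grignard formation from the primary chloride and acylation with the Weinreb amide, whose five-membered magnesium chelate holds the tetrahedral intermediate until work-up and so stops at the ketone (Weinreb ketone synthesis).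

Step 11
Reactants: 17 (5S)-1-[(4S)-2,2-dimethyl-1,3-dioxolan-4-yl]-5-methyl-8-[(2S)-2,6,6-trimethyloxan-2-yl]octan-1-one
Product: 18 (4R)-2,2-dimethyl-4-{(6R)-6-methyl-9-[(2S)-2,6,6-trimethyloxan-2-yl]non-1-en-2-yl}-1,3-dioxolane
Conditions: Ph3PCH3Br, KHMDS, THF, 0 °C; then 17, −78 → 0 °C
Reagents that add atoms: methyltriphenylphosphonium bromide, C[P+](c1ccccc1)(c1ccccc1)c1ccccc1.[Br-]
Why: Wittig methylenation with the non-stabilized ylide converts the ketone into the 1,1-disubstituted alkene; adding the ketone cold to the preformed ylide should outrun enolization of the α-alkoxy ketone, so the dioxolane centre keeps its configuration.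

Step 12
Reactants: 18 (4R)-2,2-dimethyl-4-{(6R)-6-methyl-9-[(2S)-2,6,6-trimethyloxan-2-yl]non-1-en-2-yl}-1,3-dioxolane
Product: 19 (2R,7R)-7-methyl-3-methylidene-10-[(2S)-2,6,6-trimethyloxan-2-yl]decane-1,2-diol
Conditions: AcOH/H2O (4:1), 40 °C
Reagents that add atoms: none
Why: Acid-catalysed hydrolysis of the isopropylidene ketal; the tertiary oxane ether and the allylic alcohol should tolerate dilute acetic acid, and no C–O bond at C2 is broken.

Step 13
Reactants: 19 (2R,7R)-7-methyl-3-methylidene-10-[(2S)-2,6,6-trimethyloxan-2-yl]decane-1,2-diol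
Product: 20 (2R,7R)-7-methyl-3-methylidene-10-[(2S)-2,6,6-trimethyloxan-2-yl]decane-1,2-diyl diacetate (target)
Conditions: Ac2O, pyridine, DMAP (cat.), CH2Cl2, 25 °C
Reagents that add atoms: acetic anhydride, CC(=O)OC(C)=O
Why: DMAP-catalysed O-acylation of the primary and the allylic secondary hydroxyl without touching any stereocentre.

**Compound list**

1 | diallyl adipate (diallyl hexanedioate) | C=CCOC(=O)CCCCC(=O)OCC=C | starting material
2 | sodium enolate of allyl 2-oxocyclopentane-1-carboxylate | [Na+].[O-]C1=C(C(=O)OCC=C)CCC1 | intermediate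
3 | allyl 1-methyl-2-oxocyclopentane-1-carboxylate (racemic) | C=CCOC(=O)C1(C)CCCC1=O | intermediate
4 | (2R)-2-methyl-2-(prop-2-en-1-yl)cyclopentan-1-one | C=CC[C@@]1(C)CCCC1=O | intermediate
5 | (R)-3,7-dimethylocta-1,6-diene ((R)-β-citronellene) | CC(C)=CCC[C@@H](C)C=C | starting material
6 | (R)-4-methylhex-5-enal | O=CCC[C@@H](C)C=C | intermediate
7 | (R)-4-methylhex-5-en-1-ol | OCCC[C@@H](C)C=C | intermediate
8 | (R)-6-chloro-3-methylhex-1-ene | ClCCC[C@@H](C)C=C | intermediate
9 | (2R)-2-[(2E,4R)-7-chloro-4-methylhept-2-en-1-yl]-2-methylcyclopentan-1-one (E drawn; alkene geometry irrelevant) | ClCCC[C@@H](C)/C=C/C[C@@]1(C)CCCC1=O | intermediate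
10 | (2S)-2-[(4S)-7-chloro-4-methylheptyl]-2-methylcyclopentan-1-one | ClCCC[C@@H](C)CCC[C@@]1(C)CCCC1=O | intermediate
11 | (6S)-6-[(4S)-7-chloro-4-methylheptyl]-6-methyloxan-2-one | ClCCC[C@@H](C)CCC[C@@]1(C)CCCC(=O)O1 | intermediate
12 | (6S)-6-[(4S)-7-chloro-4-methylheptyl]-2,6-dimethyloxan-2-ol (C2 epimers) | ClCCC[C@@H](C)CCC[C@@]1(C)CCCC(C)(O)O1 | intermediate
13 | (2S)-2-[(4S)-7-chloro-4-methylheptyl]-2,6,6-trimethyloxane | ClCCC[C@@H](C)CCC[C@@]1(C)CCCC(C)(C)O1 | intermediate
14 | methyl (4S)-2,2-dimethyl-1,3-dioxolane-4-carboxylate | COC(=O)[C@@H]1COC(C)(C)O1 | starting material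
15 | (4S)-N-methoxy-N,2,2-trimethyl-1,3-dioxolane-4-carboxamide | CON(C)C(=O)[C@@H]1COC(C)(C)O1 | intermediate
16 | {(4S)-4-methyl-7-[(2S)-2,6,6-trimethyloxan-2-yl]heptyl}magnesium chloride | Cl[Mg]CCC[C@@H](C)CCC[C@@]1(C)CCCC(C)(C)O1 | intermediate
17 | (5S)-1-[(4S)-2,2-dimethyl-1,3-dioxolan-4-yl]-5-methyl-8-[(2S)-2,6,6-trimethyloxan-2-yl]octan-1-one | O=C(CCC[C@@H](C)CCC[C@@]1(C)CCCC(C)(C)O1)[C@@H]1COC(C)(C)O1 | intermediate
18 | (4R)-2,2-dimethyl-4-{(6R)-6-methyl-9-[(2S)-2,6,6-trimethyloxan-2-yl]non-1-en-2-yl}-1,3-dioxolane | C=C(CCC[C@@H](C)CCC[C@@]1(C)CCCC(C)(C)O1)[C@@H]1COC(C)(C)O1 | intermediate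
19 | (2R,7R)-7-methyl-3-methylidene-10-[(2S)-2,6,6-trimethyloxan-2-yl]decane-1,2-diol | C=C(CCC[C@@H](C)CCC[C@@]1(C)CCCC(C)(C)O1)[C@H](CO)O | intermediate
20 | (2R,7R)-7-methyl-3-methylidene-10-[(2S)-2,6,6-trimethyloxan-2-yl]decane-1,2-diyl diacetate | C=C(CCC[C@@H](C)CCC[C@@]1(C)CCCC(C)(C)O1)[C@H](COC(C)=O)OC(C)=O | target

**Step count and risks**

Total step count: 13 (the one-flask sequences of steps 1, 3, 5 and 10 are counted once each).

Longest linear sequence: 10 steps (steps 1, 2, 5, 6, 7, 8, 10, 11, 12, 13).

The three steps most likely to fail: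

Step 8 (methyl transfer to the hemiketal). The hemiketal can open to its hydroxy-ketone tautomer and trimethylaluminium can add directly to that ketone, or the oxocarbenium ion can lose a proton, so that an acyclic diol or enol ethers would form instead of the gem-dimethyl ether. The fallback sets out from lactone 11 (steps 7 and 8 are bypassed) and comes back at 13. Carbonyl methylenation of 11 with Cp2TiMe2 (toluene, 70 °C) should give the exocyclic enol ether (2S)-2-[(4S)-7-chloro-4-methylheptyl]-2-methyl-6-methylideneoxane F1, in which the ring cannot open. Acid-catalysed addition of methanol (PPTS, MeOH, 0 °C) should give the cyclic methyl ketal (6S)-6-[(4S)-7-chloro-4-methylheptyl]-2-methoxy-2,6-dimethyloxane F2. AlMe3 with TMSOTf in CH2Cl2 should then exchange the methoxy group for methyl through the same oxocarbenium ion, now without a free ketone, to give 13.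

Step 2 (enantioselective allylation). Facial discrimination on the five-membered palladium enolate may be incomplete; the minor enantiomer would later appear as the C2 epimer of the oxane, which cannot be removed once the remote C7 centre is attached. The fallback replaces asymmetric catalysis by enzymatic desymmetrization; it does not branch from a numbered compound but replaces 1–3, and it comes back at 4. Commercial 2-methylcyclopentane-1,3-dione (CC1C(=O)CCC1=O) would be C-allylated (allyl bromide, aqueous NaOH) to the prochiral 2-methyl-2-(prop-2-en-1-yl)cyclopentane-1,3-dione F3. A ketoreductase with NADPH recycling (or fermenting baker's yeast), chosen for this sense of induction, should reduce one of the two enantiotopic carbonyl groups to (2S,3S)-3-hydroxy-2-methyl-2-(prop-2-en-1-yl)cyclopentan-1-one F4, from which any diastereomeric ketol can be removed by chromatography. 1,1'-Thiocarbonyldiimidazole (DMAP, CH2Cl2) should give O-[(1S,2S)-2-methyl-3-oxo-2-(prop-2-en-1-yl)cyclopentyl] 1H-imidazole-1-carbothioate F5, and Barton–McCombie deoxygenation (Bu3SnH, AIBN, toluene, 110 °C) should return (R)-4.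

Step 11 (Wittig methylenation). The basic ylide may enolize the α-alkoxy ketone, which would lead to epimerization at the dioxolane carbon or to β-elimination of the ring oxygen. The fallback sets out from ketone 17 and comes back at 18. Addition of the weakly basic organocerium reagent made from Me3SiCH2MgCl and CeCl3 (THF, −78 °C) should give the β-hydroxysilane 2-[(4S)-2,2-dimethyl-1,3-dioxolan-4-yl]-6-methyl-1-(trimethylsilyl)-9-[(2S)-2,6,6-trimethyloxan-2-yl]nonan-2-ol F6 (both carbinol epimers; other centres as in 17). Peterson elimination (KH, THF, 0 °C) should then give 18 without an enolizable ketone ever meeting a base.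

Further compounds
F1 | step 8 | (2S)-2-[(4S)-7-chloro-4-methylheptyl]-2-methyl-6-methylideneoxane | ClCCC[C@@H](C)CCC[C@@]1(C)CCCC(=C)O1
F2 | step 8 | (6S)-6-[(4S)-7-chloro-4-methylheptyl]-2-methoxy-2,6-dimethyloxane (C2 epimers) | ClCCC[C@@H](C)CCC[C@@]1(C)CCCC(C)(OC)O1
F3 | step 2 | 2-methyl-2-(prop-2-en-1-yl)cyclopentane-1,3-dione | C=CCC1(C)C(=O)CCC1=O
F4 | step 2 | (2S,3S)-3-hydroxy-2-methyl-2-(prop-2-en-1-yl)cyclopentan-1-one | C=CC[C@@]1(C)[C@@H](O)CCC1=O
F5 | step 2 | O-[(1S,2S)-2-methyl-3-oxo-2-(prop-2-en-1-yl)cyclopentyl] 1H-imidazole-1-carbothioate | C=CC[C@@]1(C)[C@@H](OC(=S)n2ccnc2)CCC1=O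
F6 | step 11 | 2-[(4S)-2,2-dimethyl-1,3-dioxolan-4-yl]-6-methyl-1-(trimethylsilyl)-9-[(2S)-2,6,6-trimethyloxan-2-yl]nonan-2-ol (carbinol epimers) | C[Si](C)(C)CC(O)(CCC[C@@H](C)CCC[C@@]1(C)CCCC(C)(C)O1)[C@@H]1COC(C)(C)O1
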